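## Structural features

The target is a 9,13;15,16-diepoxylabdane (labdane numbering is used throughout). Rings A and B form a trans-decalin; C9 is the spiro atom of a tetrahydrofuran (ring C: O, C9, C11, C12, C13), and C13 is the spiro atom of a 2,3-dihydrofuran (ring D: C13, C14=C15, O, C16). Ring A carries only the geminal methyl groups on C4 and meets ring B at C5 (α-H) and quaternary C10 (β-CH3). Ring B is fully substituted: 6β-acetoxy, C7 ketone, 8α-methyl and 9α-oxygen. Five stereocentres are clustered (C6, C5, C10, C9, C8); the sixth, quaternary C13, is remote and related to C9 only across ring C. Three groups are fragile: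

- The 6β-acetate is axial, syn to the axial methyl groups on C4 and C10, and α to the ketone, so it is the less stable C6 epimer.
- The C9–O bond is β to the ketone, so base can reopen ring C by β-elimination and epimerize C8.
- The C13–O bond is allylic to the enol ether, so acid ionizes it and aromatizes ring D to a furan.

The real difficulties are the vicinal fully substituted C9/C10 pair, oxygen on the hindered β face of C6, absolute control of C13, and carrying the enol ether to the end. The key step exploits the bareness of ring A: a chiral-pool cyclohexenone can serve as ring B with C5, the C4 carbons (as an isopropenyl group), the C8 methyl and the C9 oxygen already in place, and ring A is then closed through one C3–C4 bond from a tertiary C4 radical.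

## Logic of the disconnections

**35 ⇒ 33.** The C14=C15 enol ether is unveiled last. Retrosynthetically water is added across it, so C15 becomes a hemiacetal carbon. This removes the acid-labile allylic ether from every earlier intermediate. The forward step must eliminate under basic, non-ionizing conditions; its regiochemistry is fixed because C13 has no hydrogen.

**33 ⇒ 32 ⇒ 31 ⇒ 30.** These are functional-group changes only: lactol back to methyl acetal, acetate back to alcohol, alcohol back to silyl ether. C15 stays locked as an acetal while the C6 oxygen is deprotected and acylated. Each forward step must leave the β-alkoxy ketone and the C6 configuration alone.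

**30 ⇒ 29.** The O–C9 bond of ring C and the C8–H bond are cut (retro-oxa-Michael). This removes the spiro junction and two stereocentres (C9, C8) and exposes a planar 8-en-7-one. The forward addition must go to the α face of C9, and the equilibrium must favour the closed ring with the C8 methyl equatorial.

**29 ⇒ 28 ⇒ 27.** The O16–C15 acetal bond is opened and C15 is traced to the terminus of a prenyl group, with the C13 and C16 oxygens tied in an acetonide. Ring D thus reduces to an alkene and a protected diol. The forward steps need alkene cleavage that spares the enone and an acetalization in which only the C16 hydroxyl can close.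

**27 ⇒ 26 ⇒ 16 + 24.** The C9–C11 bond is cut and the C7 carbonyl is transposed back to C9. The molecule splits into a decalin enone and a C6 side chain of similar complexity. The forward step is a 1,2-addition to a hindered ketone without α-hydrogens, followed by an oxidative 1,3-transposition.

**24 ⇒ 23 ⇒ 22 ⇒ 21 ⇒ 18 + 19 ⇒ 17.** The C13–C14 bond is cut and the oxygens are traced to a hydroxy diacid. C13 then comes from the chiral pool. The forward alkylation must go with retention at the carbinol carbon, and the two primary hydroxyls must be told apart, which the 1,2-acetonide does.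

**16 ⇒ 15 ⇒ 14 ⇒ 13.** The C6–O bond is traced through a C6 ketone to a C6 methylene. The 6β oxygen is syn to two axial methyl groups, so a late enolate oxidation of the C7 ketone would be expected to deliver oxygen from the open α face and give the wrong epimer. Hydride addition to a C6 carbonyl from that same α face gives the right one. The forward steps need γ-oxidation of the enone and reduction of the C6 carbonyl in preference to C9.

**13 ⇒ 12 ⇒ 11 ⇒ 9.** The C1 carbonyl is put back. It is not in the target, but it activates the radical acceptor. The forward removal needs enolization at C2 only and hydrogenation of C1=C2 without touching C7=C8.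

**9 ⇒ 8.** The C3–C4 bond is cut, opening ring A to a monocyclic triene-dione with C5 and C10 set. The forward step must generate a C4 radical selectively beside two enones and close in the 6-endo mode.

**8 ⇒ 7 ⇒ 4 + 5; 4 ⇒ 1 + 2.** The C10–C1 and C10–CH3 bonds are cut, leaving the terpene 1 and two one- to three-carbon electrophiles. The second electrophile must enter anti to the isopropenyl group so that the two arms that will form ring A are trans.

## Other disconnections considered

**Alternative 1:** The cut is the O–C9 bond of ring C. In the forward sense a Co(salen) complex with a silane and an N-fluoropyridinium oxidant would transfer a hydrogen atom to C11 of the exocyclic alkene A2. The tertiary C9 radical would be oxidized to the cation and captured by the C13 hydroxyl to give the spiro ether A1, with C7 masked as a dioxolane and ring D as a methyl acetal.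
- In its favour: the closure is irreversible and nearly neutral, so it does not depend on a conjugate-addition equilibrium. On this point it is the better plan. C13 arrives preset in the side chain, which is equal to the chosen plan.
- Against it here: A2 needs a regiodefined trisubstituted alkene at neopentyl C9. The C7 ketone must be protected and released. The 6β-acetate and C8 methyl must already be in place. A cation at C9 beside quaternary C10 can lose a proton or suffer a 1,2-methyl shift.
- Comparison: both plans use metal-hydride hydrogen-atom transfer, but here it serves ring C and leaves the decalin unsolved, so it complements the chosen key step more than it replaces it. In step count it would trade steps 18–20 for alkene formation and ketal handling, about equal.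

**Alternative 2:** The cut removes C4–C5 and C9–C10 and opens rings A and B to the acyclic (S)-epoxy β-keto ester A4. In the forward sense MeAlCl2 would open the epoxide, the C5=C10 alkene would attack C4, and the β-keto ester would trap the C10 cation through C9, giving the 3β-hydroxy-8-oxo decalin A3.
- In its favour: two rings, two C–C bonds and the C5 and C10 centres arise in one step from a linear precursor whose only stereocentre comes from an asymmetric epoxidation. In bond-forming economy it is the better plan.
- Against it here: the target has no C3 oxygen, so that hydroxyl must be removed. The ketone is on C8, not C7, so the C8 methyl, the C7 carbonyl and the C6 acetate still need a carbonyl transposition. The C11 ester must be homologated and C9 hydroxylated. Cationic bicyclizations of this kind tend to be accompanied by partly cyclized and eliminated material.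
- Comparison: the chosen plan maps the ring B oxidation pattern directly, and its radical closure tolerates two enones that a strong Lewis acid would not. In step count the two are judged about equal once the C3 oxygen and the C8-to-C7 shift are paid for.

**Alternative 3:** The cut removes C5–C10 and C8–C9 and opens rings A and B to the triene A6, a (Z)-alkylidene dioxolanone tethered to a terminal diene. In the forward sense a thermal intramolecular Diels–Alder reaction would add the C5=C6–C7=C8 diene across the exocyclic C9=C10 alkene and give the trans-fused Δ6-decalin A5 with the dioxolanone spiro at C9.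
- In its favour: both rings, quaternary C10 and above all the 9α-oxygen together with C11 are set in one step under control of the tert-butyl acetal. This is better than the chosen plan, where C9 is set late by a reversible addition. The C6=C7 alkene is also a direct handle for the ring B oxygens.
- Against it here: a tetrasubstituted dienophile and a diene terminus beside the gem-dimethyl carbon make a sluggish cycloaddition likely. The trans ring fusion depends on one of two competing transition-state geometries. The C8 methyl is absent from A5 and C13 is not addressed.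
- Comparison: in step count the alternative is equal at best, because the acyclic triene needs its own assembly, whereas the chosen plan reaches the decalin in four steps from a chiral-pool terpene.

Key step: step 4

Remark: C15 of 29–34 and the carbinol carbon of 7 are carried as mixtures of epimers; both centres become trigonal later, so this has no consequence.

## Route

Step 1
Reactants: 1 (R)-(−)-carvone; 2 iodomethane
Product: 4 trans-6-methylcarvone [(5R,6S)-2,6-dimethyl-5-(prop-1-en-2-yl)cyclohex-2-en-1-one; minor cis epimer carried along], via lithium enolate 3 (not isolated)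
Conditions: LiN(i-Pr)2, THF, −78 °C; MeI, −78 → −20 °C
Reagents that add atoms: none
Why: Kinetic deprotonation at the α′ carbon gives the cross-conjugated enolate, which is methylated mainly anti to the isopropenyl group (enolate alkylation); the epimer ratio is immaterial because this carbon becomes trigonal again in step 2.

Step 2
Reactants: 4 trans-6-methylcarvone; 5 acrolein
Product: 7 aldol adduct 6-(1-hydroxyprop-2-enyl)-6-methylcarvone (hydroxyallyl group trans to isopropenyl; carbinol epimers), via lithium enolate 6 (not isolated)
Conditions: LiN(i-Pr)2, THF, −78 °C; acrolein, −78 °C; AcOH, −78 °C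
Reagents that add atoms: none
Why: The tetrasubstituted enolate adds 1,2 to acrolein on the face opposite the neighbouring isopropenyl group (kinetic lithium aldol reaction), which sets quaternary C10 with the methyl cis and the three-carbon arm trans to the future C4; the cold acidic quench forestalls retro-aldol cleavage.

Step 3
Reactants: 7 aldol adduct
Product: 8 6-acryloyl-6-methylcarvone (acryloyl trans to isopropenyl)
Conditions: DMP, CH2Cl2, 0 °C → rt
Reagents that add atoms: none
Why: Periodinane oxidation of the allylic carbinol is near-neutral and gives the non-enolizable β-diketone; the vinyl ketone is used without storage.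

Step 4
Reactants: 8 6-acryloyl-6-methylcarvone
Product: 9 trans-fused 4,4,8,10-tetramethyldecal-7-ene-1,9-dione (5α-H; 10β-CH3)
Conditions: Fe(acac)3 (0.3 equiv), PhSiH3 (2.5 equiv), EtOH–HOCH2CH2OH 5:1, 60 °C
Reagents that add atoms: none
Why: Fe(acac)3 and PhSiH3 in ethanol generate an iron hydride (trivalent iron) that transfers a hydrogen atom to the terminal CH2 of the isopropenyl group, the only electron-rich alkene of 8, creating the second C4 methyl and a nucleophilic tertiary radical at C4. This radical adds to the unsubstituted terminus C3 of the vinyl ketone, forming C3–C4 and closing ring A in the 6-endo-trig mode; 5-exo attack at C2 is polarity-mismatched and more hindered. The resulting α-keto radical at C2 is reduced by divalent iron to the enolate and protonated by the solvent, which returns trivalent iron. The closest known reaction type is the iron-hydride reductive olefin coupling, a hydrogen-atom-transfer Giese reaction, run intramolecularly. No new stereocentre is formed: C4 becomes a gem-dimethyl carbon and C2 a methylene, and the trans ring fusion follows from the C5 and C10 configurations fixed in steps 1 and 2, because the acryloyl and isopropenyl arms are trans on ring B and can only bridge diequatorially. The step needs hydrogen delivery to the 1,1-disubstituted alkene beside two enones, which the preference of metal-hydride transfer for electron-rich alkenes secures, and ring closure ahead of reduction of the radical, which quaternary C10 and the proximity of the two arms secure.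

Step 5
Reactants: 9 decalin-1,9-dione
Product: 11 C1 enol triflate of 9 (1-triflyloxy-1,7-dien-9-one), via lithium C1 enolate 10 (not isolated)
Conditions: LiN(SiMe3)2, THF, −78 °C; PhNTf2, −78 → 0 °C; H2O
Reagents that add atoms: N-phenylbis(trifluoromethanesulfonimide) O=S(=O)(N(c1ccccc1)S(=O)(=O)C(F)(F)F)C(F)(F)F
Why: The C2 hydrogens are the only α-hydrogens of the diketone (C10 is quaternary and the C9 ketone can enolize only through its γ position), so the base gives one enolate, which PhNTf2 traps on oxygen (enol triflate formation).

Step 6
Reactants: 11 C1 enol triflate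
Product: 12 4,4,8,10-tetramethyldecala-1,7-dien-9-one
Conditions: Pd(OAc)2 (5 mol %), PPh3, Bu3N, HCO2H, DMF, 60 °C
Reagents that add atoms: none
Why: Palladium-catalysed formate reduction of the vinyl triflate (oxidative addition to zerovalent palladium, formate exchange, decarboxylation, reductive elimination) replaces the C1 oxygen by hydrogen and leaves the enone alone.

Step 7
Reactants: 12 dienone
Product: 13 4,4,8,10-tetramethyldecal-7-en-9-one (5α-H; 10β-CH3)
Conditions: RhCl(PPh3)3 (10 mol %), H2 (1 atm), benzene–EtOH, rt
Reagents that add atoms: none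
Why: RhCl(PPh3)3 hydrogenates the cis-disubstituted C1=C2 alkene far faster than the trisubstituted, conjugated C7=C8 alkene (chemoselective homogeneous hydrogenation), which completes removal of the C1 carbonyl.

Step 8
Reactants: 13 enone
Product: 14 4,4,8,10-tetramethyldecal-7-ene-6,9-dione
Conditions: Pd(OH)2/C (5 mol %), t-BuOOH (5 equiv), K2CO3 (0.25 equiv), CH2Cl2, 4 → 24 °C
Reagents that add atoms: tert-butyl hydroperoxide CC(C)(C)OO
Why: Pd(OH)2/C with t-BuOOH oxidizes the γ-methylene of an α,β-enone to the 1,4-enedione through an allylic tert-butyl peroxide; C6 is the only ring CH2 that is both allylic and γ to the carbonyl.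

Step 9
Reactants: 14 enedione
Product: 15 6β-hydroxy-4,4,8,10-tetramethyldecal-7-en-9-one
Conditions: NaBH4, CeCl3·7H2O, MeOH, −78 °C
Reagents that add atoms: none
Why: The C6 carbonyl is far more accessible than the C9 carbonyl, which lies between quaternary C10 and the methyl-bearing C8 (the same bias as in 2,6,6-trimethylcyclohexene-1,4-dione); cerium-assisted 1,2-reduction (Luche) delivers hydride from the open α face, opposite the axial methyls on C4 and C10, and sets the axial 6β-hydroxyl.

Step 10
Reactants: 15 6β-hydroxy enone
Product: 16 6β-(tert-butyldimethylsilyloxy)-4,4,8,10-tetramethyldecal-7-en-9-one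
Conditions: TBSOTf, 2,6-lutidine, CH2Cl2, 0 °C → rt
Reagents that add atoms: tert-butyldimethylsilyl trifluoromethanesulfonate CC(C)(C)[Si](C)(C)OS(=O)(=O)C(F)(F)F
Why: The silyl triflate silylates even this hindered axial alcohol; the ether has to survive an organolithium, hexavalent chromium and acidic methanol.

Step 11
Reactants: 17 (S)-malic acid
Product: 18 cis-(2S,5S)-2-tert-butyl-5-(carboxymethyl)-1,3-dioxolan-4-one
Conditions: pivalaldehyde, TsOH·H2O (cat.), H2SO4 (cat.), pentane, reflux (water separator)
Reagents that add atoms: pivalaldehyde CC(C)(C)C=O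
Why: Acid-catalysed acetalization of the α-hydroxy acid unit gives the cis-dioxolanone as the thermodynamic, crystalline isomer; the acetal centre stores the chirality of the carbinol carbon (self-regeneration of stereocentres).

Step 12
Reactants: 18 dioxolanone acid; 19 prenyl bromide (1-bromo-3-methylbut-2-ene)
Product: 21 (2S,5S)-2-tert-butyl-5-(carboxymethyl)-5-(3-methylbut-2-enyl)-1,3-dioxolan-4-one (prenyl trans to tert-butyl), via dilithium dianion 20 (not isolated)
Conditions: LiN(SiMe3)2 (2.2 equiv), THF, −78 °C; prenyl bromide, −78 → −20 °C; 1 M HCl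
Reagents that add atoms: none
Why: The carboxylate–enolate dianion is alkylated on the face opposite the tert-butyl group, so the prenyl group takes the place of the original hydrogen with overall retention and sets the future C13. A prenyl rather than an allyl group is used because the alkyllithium of step 16 cannot cyclize onto a trisubstituted alkene.

Step 13
Reactants: 21 prenylated dioxolanone acid
Product: 22 (S)-2-(3-methylbut-2-enyl)butane-1,2,4-triol
Conditions: LiAlH4, THF, 0 °C → reflux; aqueous NaOH work-up
Reagents that add atoms: none
Why: LiAlH4 reduces the carboxylate and the dioxolanone carbonyl and releases the pivalaldehyde auxiliary as neopentyl alcohol; the quaternary carbinol carbon is not touched.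

Step 14
Reactants: 22 triol
Product: 23 (S)-2-[2,2-dimethyl-4-(3-methylbut-2-enyl)-1,3-dioxolan-4-yl]ethanol
Conditions: 2,2-dimethoxypropane, TsOH·H2O (cat.), acetone, rt
Reagents that add atoms: 2,2-dimethoxypropane COC(C)(C)OC
Why: Thermodynamic acetonide formation prefers the five-membered dioxolane across the 1,2-diol, which ties the C13 and C16 oxygens together and leaves only the C11 hydroxyl free.

Step 15
Reactants: 23 acetonide alcohol
Product: 24 (S)-4-(2-iodoethyl)-2,2-dimethyl-4-(3-methylbut-2-enyl)-1,3-dioxolane
Conditions: I2, PPh3, imidazole, CH2Cl2, 0 °C → rt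
Reagents that add atoms: iodine II
Why: Appel-type iodination of the primary alcohol under buffered conditions leaves the acetonide and the alkene intact.

Step 16
Reactants: 24 iodide; 16 silyloxy enone
Product: 26 C9 carbinol (9β-hydroxy-7-ene carrying the acetonide side chain 9α), via organolithium 25 (not isolated)
Conditions: 24, t-BuLi (2.1 equiv), Et2O–pentane, −78 °C; then 16, −78 → −40 °C; H2O
Reagents that add atoms: none
Why: Iodine–lithium exchange gives a primary alkyllithium that is stable at −78 °C (γ-alkoxy, no feasible 5-exo carbolithiation), and it adds 1,2 to the C9 ketone, which has no α-hydrogens, from the α face opposite the C10 methyl. The configuration of the new carbinol is irrelevant because C9 becomes trigonal in step 17.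

Step 17
Reactants: 26 C9 carbinol
Product: 27 6β-(tert-butyldimethylsilyloxy)-8-en-7-one with the acetonide side chain on C9
Conditions: pyridinium chlorochromate C5H5NH[CrO3Cl], 4 Å molecular sieves, CH2Cl2, rt
Reagents that add atoms: pyridinium chlorochromate [O-][Cr](=O)(=O)Cl.c1cc[nH+]cc1
Why: The tertiary allylic chromate ester undergoes a [3,3] shift to C7 and is oxidized there (Babler–Dauben oxidative transposition), giving the 8-en-7-one with the side chain on C9 and the 6β-silyloxy group untouched.

Step 18
Reactants: 27 enone
Product: 28 C15 aldehyde (prenyl group cleaved; acetonide and enone intact)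
Conditions: OsO4 (2 mol %), NaIO4 (4 equiv), 2,6-lutidine, dioxane–H2O 3:1, rt
Reagents that add atoms: sodium periodate [Na+].[O-]I(=O)(=O)=O
Why: OsO4 dihydroxylates the electron-rich trisubstituted prenyl alkene much faster than the electron-poor tetrasubstituted enone alkene, and NaIO4 cleaves the diol in situ (Lemieux–Johnson cleavage).

Step 19
Reactants: 28 aldehyde
Product: 29 13-hydroxy-8-en-7-one with ring D closed as the C15 methyl acetal (C15 epimers)
Conditions: TsOH·H2O (10 mol %), MeOH, rt
Reagents that add atoms: methanol CO
Why: Acidic methanol removes the acetonide, and the freed C16 hydroxyl closes on the aldehyde to a five-membered oxocarbenium ion that methanol captures (Fischer-type glycosidation). The C13 hydroxyl cannot compete because it would form an oxetane, so it is left as the only free hydroxyl.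

Step 20
Reactants: 29 hydroxy enone
Product: 30 6β-(tert-butyldimethylsilyloxy)-15-methoxy-9α,13;15,16-diepoxylabdan-7-one
Conditions: t-BuOK (0.2 equiv), THF–t-BuOH, 0 °C → rt; AcOH
Reagents that add atoms: none
Why: The tertiary C13 alkoxide adds to C9 in a 5-exo-trig intramolecular oxa-Michael reaction, a known way to close ethers at fully substituted β carbons of enones; attack is axial and from the α face, anti to the C10 methyl, which sets 9α-O, and reversible protonation of the enolate places the C8 methyl equatorial (α). C13 is not touched and keeps the configuration from step 12; the C6 hydrogen lies near the carbonyl plane under the bulky silyl ether, which should protect C6 from epimerization.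

Step 21
Reactants: 30 silyl ether
Product: 31 6β-hydroxy-15-methoxy-9α,13;15,16-diepoxylabdan-7-one
Conditions: HF·pyridine, pyridine, THF, 0 °C → rt
Reagents that add atoms: none
Why: Buffered HF·pyridine cleaves the hindered silyl ether without the basic conditions that could reopen ring C by β-elimination; the methyl acetal is stable in this anhydrous medium.

Step 22
Reactants: 31 6β-alcohol
Product: 32 6β-acetoxy-15-methoxy-9α,13;15,16-diepoxylabdan-7-one
Conditions: Ac2O, DMAP, pyridine, CH2Cl2, rt
Reagents that add atoms: acetic anhydride CC(=O)OC(C)=O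
Why: DMAP-catalysed acylation esterifies the axial 6β-hydroxyl, the only free hydroxyl, with no base strong enough to epimerize C6 or C8.

Step 23
Reactants: 32 methyl acetal
Product: 33 6β-acetoxy-15-hydroxy-9α,13;15,16-diepoxylabdan-7-one (lactol; C15 epimers)
Conditions: AcOH–H2O–THF 3:1:1, 35 °C
Reagents that add atoms: water O
Why: Mild aqueous acid hydrolyses the 2-deoxyfuranoside-type acetal to the lactol. Ring D has no enol ether at this stage, so the C13–O bond is not allylic and should not ionize; the acetate and the β-alkoxy ketone tolerate the conditions.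

Step 24
Reactants: 33 lactol
Product: 35 6β-acetoxy-9α,13;15,16-diepoxylabd-14-en-7-one (target), via lactol mesylate 34 (not isolated)
Conditions: MsCl, Et3N (excess), CH2Cl2, −20 °C → rt; NaHCO3 work-up, Et3N-deactivated silica
Reagents that add atoms: none
Why: Sulfonylation of the anomeric hydroxyl and elimination by Et3N is the standard lactol-to-glycal dehydration; only C14 carries a β-hydrogen because C13 is quaternary, so the C14=C15 enol ether forms regiospecifically, and the medium stays basic, which protects the acid-labile product.

## Compound list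

1 | (R)-(−)-carvone | CC1=CC[C@H](CC1=O)C(C)=C | starting material
2 | iodomethane | CI | starting material
3 | lithium α′-enolate of 1 | [Li+].[O-]C1=C[C@@H](CC=C1C)C(C)=C | intermediate (not isolated)
4 | trans-6-methylcarvone, (5R,6S)-2,6-dimethyl-5-(prop-1-en-2-yl)cyclohex-2-en-1-one | C1C=C(C)C(=O)[C@@H](C)[C@@H]1C(C)=C | intermediate
5 | acrolein | C=CC=O | starting material
6 | lithium enolate of 4 | [Li+].[O-]C1=C(C)[C@@H](CC=C1C)C(C)=C | intermediate (not isolated)
7 | 6-(1-hydroxyprop-2-enyl)-6-methylcarvone, hydroxyallyl trans to isopropenyl, carbinol epimers | C1C=C(C)C(=O)[C@@](C)(C(O)C=C)[C@@H]1C(C)=C | intermediate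
8 | 6-acryloyl-6-methylcarvone, acryloyl trans to isopropenyl | C1C=C(C)C(=O)[C@@](C)(C(=O)C=C)[C@@H]1C(C)=C | intermediate
9 | trans-fused 4,4,8,10-tetramethyldecal-7-ene-1,9-dione (5α-H, 10β-CH3) | C1C=C(C)C(=O)[C@@]2(C)C(=O)CCC(C)(C)[C@H]12 | intermediate
10 | lithium C1 enolate of 9 | C1C=C(C)C(=O)[C@@]2(C)C([O-])=CCC(C)(C)[C@H]12.[Li+] | intermediate (not isolated)
11 | C1 enol triflate of 9 | C1C=C(C)C(=O)[C@@]2(C)C(OS(=O)(=O)C(F)(F)F)=CCC(C)(C)[C@H]12 | intermediate
12 | 4,4,8,10-tetramethyldecala-1,7-dien-9-one | C1C=C(C)C(=O)[C@@]2(C)C=CCC(C)(C)[C@H]12 | intermediate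
13 | 4,4,8,10-tetramethyldecal-7-en-9-one (5α-H, 10β-CH3) | C1C=C(C)C(=O)[C@@]2(C)CCCC(C)(C)[C@H]12 | intermediate
14 | 4,4,8,10-tetramethyldecal-7-ene-6,9-dione | O=C1C=C(C)C(=O)[C@@]2(C)CCCC(C)(C)[C@H]12 | intermediate
15 | 6β-hydroxy-4,4,8,10-tetramethyldecal-7-en-9-one | O[C@@H]1C=C(C)C(=O)[C@@]2(C)CCCC(C)(C)[C@H]12 | intermediate
16 | 6β-(tert-butyldimethylsilyloxy)-4,4,8,10-tetramethyldecal-7-en-9-one | CC(C)(C)[Si](C)(C)O[C@@H]1C=C(C)C(=O)[C@@]2(C)CCCC(C)(C)[C@H]12 | intermediate
17 | (S)-malic acid | OC(=O)C[C@H](O)C(=O)O | starting material
18 | cis-(2S,5S)-2-tert-butyl-5-(carboxymethyl)-1,3-dioxolan-4-one | CC(C)(C)[C@H]1O[C@@H](CC(=O)O)C(=O)O1 | intermediate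
19 | prenyl bromide (1-bromo-3-methylbut-2-ene) | CC(C)=CCBr | starting material
20 | dilithium carboxylate–enolate dianion of 18 | CC(C)(C)[C@H]1OC(CC(=O)[O-])=C([O-])O1.[Li+].[Li+] | intermediate (not isolated)
21 | (2S,5S)-2-tert-butyl-5-(carboxymethyl)-5-(3-methylbut-2-enyl)-1,3-dioxolan-4-one | CC(C)(C)[C@H]1O[C@@](CC=C(C)C)(CC(=O)O)C(=O)O1 | intermediate
22 | (S)-2-(3-methylbut-2-enyl)butane-1,2,4-triol | OCC[C@](CC=C(C)C)(O)CO | intermediate
23 | (S)-2-[2,2-dimethyl-4-(3-methylbut-2-enyl)-1,3-dioxolan-4-yl]ethanol | OCC[C@]1(CC=C(C)C)OC(C)(C)OC1 | intermediate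
24 | (S)-4-(2-iodoethyl)-2,2-dimethyl-4-(3-methylbut-2-enyl)-1,3-dioxolane | ICC[C@]1(CC=C(C)C)OC(C)(C)OC1 | intermediate
25 | organolithium from 24 | [Li]CC[C@]1(CC=C(C)C)OC(C)(C)OC1 | intermediate (not isolated)
26 | C9 carbinol: 9β-hydroxy-6β-silyloxy-7-ene with the acetonide side chain 9α | CC(C)(C)[Si](C)(C)O[C@@H]1C=C(C)[C@@](O)(CC[C@]3(CC=C(C)C)OC(C)(C)OC3)[C@@]2(C)CCCC(C)(C)[C@H]12 | intermediate
27 | 6β-silyloxy-8-en-7-one with the acetonide side chain on C9 | CC(C)(C)[Si](C)(C)O[C@@H]1C(=O)C(C)=C(CC[C@]3(CC=C(C)C)OC(C)(C)OC3)[C@@]2(C)CCCC(C)(C)[C@H]12 | intermediate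
28 | C15 aldehyde of 27 | CC(C)(C)[Si](C)(C)O[C@@H]1C(=O)C(C)=C(CC[C@]3(CC=O)OC(C)(C)OC3)[C@@]2(C)CCCC(C)(C)[C@H]12 | intermediate
29 | 13-hydroxy-6β-silyloxy-8-en-7-one, ring D as C15 methyl acetal (C15 epimers) | CC(C)(C)[Si](C)(C)O[C@@H]1C(=O)C(C)=C(CC[C@@]3(O)CC(OC)OC3)[C@@]2(C)CCCC(C)(C)[C@H]12 | intermediate
30 | 6β-(tert-butyldimethylsilyloxy)-15-methoxy-9α,13;15,16-diepoxylabdan-7-one | CC(C)(C)[Si](C)(C)O[C@@H]1C(=O)[C@@H](C)[C@]2(CC[C@]3(CC(OC)OC3)O2)[C@@]2(C)CCCC(C)(C)[C@H]12 | intermediate
31 | 6β-hydroxy-15-methoxy-9α,13;15,16-diepoxylabdan-7-one | O[C@@H]1C(=O)[C@@H](C)[C@]2(CC[C@]3(CC(OC)OC3)O2)[C@@]2(C)CCCC(C)(C)[C@H]12 | intermediate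
32 | 6β-acetoxy-15-methoxy-9α,13;15,16-diepoxylabdan-7-one | CC(=O)O[C@@H]1C(=O)[C@@H](C)[C@]2(CC[C@]3(CC(OC)OC3)O2)[C@@]2(C)CCCC(C)(C)[C@H]12 | intermediate
33 | 6β-acetoxy-15-hydroxy-9α,13;15,16-diepoxylabdan-7-one (lactol) | CC(=O)O[C@@H]1C(=O)[C@@H](C)[C@]2(CC[C@]3(CC(O)OC3)O2)[C@@]2(C)CCCC(C)(C)[C@H]12 | intermediate
34 | C15 mesylate of 33 | CC(=O)O[C@@H]1C(=O)[C@@H](C)[C@]2(CC[C@]3(CC(OS(C)(=O)=O)OC3)O2)[C@@]2(C)CCCC(C)(C)[C@H]12 | intermediate (not isolated)
35 | (5S,6S,8S,9R,10S,13R)-6-acetoxy-9,13;15,16-diepoxylabd-14-en-7-one | CC(=O)O[C@@H]1C(=O)[C@@H](C)[C@]2(CC[C@]3(C=COC3)O2)[C@@]2(C)CCCC(C)(C)[C@H]12 | target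

## Step count and least certain steps

Total: 24 steps. Longest linear sequence: 19 steps from 1 (steps 1–10 and 16–24); the side-chain branch from 17 is 5 steps (11–15).

**Step 4 (key step).** What may go wrong: hydrogen delivery to the vinyl ketone instead of the isopropenyl group, reduction of the C4 radical before ring closure, or oligomerization of the vinyl ketone. Fallback (the same radical from a carbon–halogen bond, so that no metal hydride meets the vinyl ketone): from 7, Markovnikov addition of HBr to the isopropenyl group (HBr, CH2Cl2, −30 °C) should give the tertiary bromide F1. DMP oxidation gives the bromo vinyl ketone F2. Slow addition of Bu3SnH with AIBN in benzene at 80 °C abstracts bromine, and the tertiary radical closes ring A in the same 6-endo Giese mode to give 9, where the route is rejoined.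

**Step 20 (ring C by oxa-Michael addition).** What may go wrong: the addition is reversible and the β carbon is fully substituted and flanked by quaternary C10, so incomplete closure, reopening by β-elimination, or epimerization at C6 while the equilibrium is established could erode the material. Fallback (polarity reversed: the C9 oxygen is made first and attacks C13 with inversion, so the mirror-image side chain is needed): it sets out from 16 and from (R)-malic acid.
- The operations of steps 11–15 on (R)-malic acid give the (2R,5R)-dioxolanone acid F3, its prenylated derivative F4, the (R)-triol F5, the (R)-acetonide alcohol F6 and the (R)-iodide F7.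
- Iodine–lithium exchange gives the organolithium F8, which adds to 16 to give the carbinol F9; oxidative transposition with C5H5NH[CrO3Cl] gives the enone F10.
- Methanolysis of the acetonide (PPTS, MeOH) gives the diol F11, and Mitsunobu cyclodehydration (PPh3, DIAD) closes the 13,16-epoxide F12 with retention at C13.
- Nucleophilic epoxidation (H2O2, NaOH, MeOH) from the α face gives the 8α,9α-epoxy ketone F13, and SmI2 (THF–MeOH, −90 °C) opens it reductively to the 9α-hydroxy ketone F14; the equatorial 8α-methyl epimer is expected from axial protonation.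
- Catalytic camphorsulfonic acid (CH2Cl2, 0 °C) lets the 9α-hydroxyl open the epoxide at tertiary C13 in the 5-exo mode with inversion, giving the spiro ether with a free C16 hydroxyl F15, now with the natural C13 configuration.
- Cleavage of the prenyl group (OsO4, NaIO4) gives the lactol F16, and PPTS in methanol converts it into 30, where the route is rejoined.

**Step 8 (γ-oxidation of the enone).** What may go wrong: slow hydrogen abstraction at C6, which is crowded by the C4 gem-dimethyl group, with competing oxidation of the C8 methyl or over-oxidation. Fallback (oxygen delivered to a dienol ether instead of C–H oxidation): from 13, TBSOTf and Et3N give the silyl dienol ether F17. Peracid oxidation at its terminal C6=C7 bond (vinylogous Rubottom oxidation) gives the 6α-hydroxy enone F18, whose configuration is irrelevant. DMP oxidation gives 14, where the route is rejoined.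

**Step 24 (final dehydration).** What may go wrong: ionization of the allylic C13–O bond of the product by the ammonium salts formed, leading to opening of ring C and aromatization of ring D, or substitution at C15 by chloride without elimination. Fallback (syn-elimination of a selenoxide under neutral conditions): from 33, N-(phenylseleno)phthalimide and Bu3P in CH2Cl2 give the C15 phenyl selenide F19. Oxidation with NaIO4 and NaHCO3 in aqueous methanol at 0 °C gives the selenoxide F20, which is not isolated and eliminates at room temperature toward C14 to give 35.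

## Further compounds

F1 | step 4 | tertiary bromide: HBr adduct of 7 at the isopropenyl group | C1C=C(C)C(=O)[C@@](C)(C(O)C=C)[C@@H]1C(C)(C)Br
F2 | step 4 | bromo vinyl ketone: HBr adduct of 8 at the isopropenyl group | C1C=C(C)C(=O)[C@@](C)(C(=O)C=C)[C@@H]1C(C)(C)Br
F3 | step 20 | cis-(2R,5R)-2-tert-butyl-5-(carboxymethyl)-1,3-dioxolan-4-one | CC(C)(C)[C@@H]1O[C@H](CC(=O)O)C(=O)O1
F4 | step 20 | (2R,5R)-2-tert-butyl-5-(carboxymethyl)-5-(3-methylbut-2-enyl)-1,3-dioxolan-4-one | CC(C)(C)[C@@H]1O[C@](CC=C(C)C)(CC(=O)O)C(=O)O1
F5 | step 20 | (R)-2-(3-methylbut-2-enyl)butane-1,2,4-triol | OCC[C@@](CC=C(C)C)(O)CO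
F6 | step 20 | (R)-2-[2,2-dimethyl-4-(3-methylbut-2-enyl)-1,3-dioxolan-4-yl]ethanol | OCC[C@@]1(CC=C(C)C)OC(C)(C)OC1
F7 | step 20 | (R)-4-(2-iodoethyl)-2,2-dimethyl-4-(3-methylbut-2-enyl)-1,3-dioxolane | ICC[C@@]1(CC=C(C)C)OC(C)(C)OC1
F8 | step 20 | organolithium from F7 (not isolated) | [Li]CC[C@@]1(CC=C(C)C)OC(C)(C)OC1
F9 | step 20 | C9 carbinol from 16 and F8 | CC(C)(C)[Si](C)(C)O[C@@H]1C=C(C)[C@@](O)(CC[C@@]3(CC=C(C)C)OC(C)(C)OC3)[C@@]2(C)CCCC(C)(C)[C@H]12
F10 | step 20 | 6β-silyloxy-8-en-7-one with the (S)-acetonide side chain | CC(C)(C)[Si](C)(C)O[C@@H]1C(=O)C(C)=C(CC[C@@]3(CC=C(C)C)OC(C)(C)OC3)[C@@]2(C)CCCC(C)(C)[C@H]12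
F11 | step 20 | 13,16-diol of F10 | CC(C)(C)[Si](C)(C)O[C@@H]1C(=O)C(C)=C(CC[C@@](O)(CO)CC=C(C)C)[C@@]2(C)CCCC(C)(C)[C@H]12
F12 | step 20 | 13,16-epoxide of the enone | CC(C)(C)[Si](C)(C)O[C@@H]1C(=O)C(C)=C(CC[C@@]3(CC=C(C)C)OC3)[C@@]2(C)CCCC(C)(C)[C@H]12
F13 | step 20 | 8α,9α-epoxy-7-ketone carrying the 13,16-epoxide | CC(C)(C)[Si](C)(C)O[C@@H]1C(=O)[C@@]4(C)O[C@@]4(CC[C@@]3(CC=C(C)C)OC3)[C@@]2(C)CCCC(C)(C)[C@H]12
F14 | step 20 | 9α-hydroxy-8α-methyl-7-ketone carrying the 13,16-epoxide | CC(C)(C)[Si](C)(C)O[C@@H]1C(=O)[C@@H](C)[C@](O)(CC[C@@]3(CC=C(C)C)OC3)[C@@]2(C)CCCC(C)(C)[C@H]12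
F15 | step 20 | 9α,13-spiro ether with free C16 hydroxyl and prenyl group on C13 | CC(C)(C)[Si](C)(C)O[C@@H]1C(=O)[C@@H](C)[C@]2(CC[C@@](CC=C(C)C)(CO)O2)[C@@]2(C)CCCC(C)(C)[C@H]12
F16 | step 20 | 6β-silyloxy-15-hydroxy-9α,13;15,16-diepoxylabdan-7-one (lactol) | CC(C)(C)[Si](C)(C)O[C@@H]1C(=O)[C@@H](C)[C@]2(CC[C@]3(CC(O)OC3)O2)[C@@]2(C)CCCC(C)(C)[C@H]12
F17 | step 8 | 9-(tert-butyldimethylsilyloxy)-4,4,8,10-tetramethyldecala-6,8-diene | C1=CC(C)=C(O[Si](C)(C)C(C)(C)C)[C@@]2(C)CCCC(C)(C)[C@H]12
F18 | step 8 | 6α-hydroxy-4,4,8,10-tetramethyldecal-7-en-9-one | O[C@H]1C=C(C)C(=O)[C@@]2(C)CCCC(C)(C)[C@H]12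
F19 | step 24 | 6β-acetoxy-15-(phenylseleno)-9α,13;15,16-diepoxylabdan-7-one | CC(=O)O[C@@H]1C(=O)[C@@H](C)[C@]2(CC[C@]3(CC([Se]c4ccccc4)OC3)O2)[C@@]2(C)CCCC(C)(C)[C@H]12
F20 | step 24 | selenoxide of F19 (not isolated) | CC(=O)O[C@@H]1C(=O)[C@@H](C)[C@]2(CC[C@]3(CC([Se](=O)c4ccccc4)OC3)O2)[C@@]2(C)CCCC(C)(C)[C@H]12
A1 | alternative 1 | 6β-acetoxy-7,7-ethylenedioxy-15-methoxy-9α,13;15,16-diepoxylabdane | CC(=O)O[C@@H]1C4(OCCO4)[C@@H](C)[C@]2(CC[C@]3(C[C@H](OC)OC3)O2)[C@@]2(C)CCCC(C)(C)[C@H]12
A2 | alternative 1 | 6β-acetoxy-7,7-ethylenedioxy-13-hydroxy-15-methoxy-15,16-epoxylabd-9(11)-ene | CC(=O)O[C@@H]1C4(OCCO4)[C@@H](C)C(=CC[C@@]3(O)C[C@H](OC)OC3)[C@@]2(C)CCCC(C)(C)[C@H]12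
A3 | alternative 2 | methyl 3β-hydroxy-4,4,10-trimethyl-8-oxo-trans-decalin-9-carboxylate | C1CC(=O)[C@H](C(=O)OC)[C@@]2(C)CC[C@H](O)C(C)(C)[C@H]12
A4 | alternative 2 | methyl (6E,10S)-10,11-epoxy-7,11-dimethyl-3-oxododec-6-enoate | COC(=O)CC(=O)CC/C=C(\C)CC[C@@H]1OC1(C)C
A5 | alternative 3 | trans-fused 4,4,10-trimethyldecal-6-ene with 2-tert-butyl-1,3-dioxolan-4-one spiro at C9 | C1=CC[C@]2(C(=O)O[C@H](C(C)(C)C)O2)[C@@]3(C)CCCC(C)(C)[C@H]13
A6 | alternative 3 | (Z)-2-tert-butyl-5-[(7E)-6,6-dimethyldeca-7,9-dien-2-ylidene]-1,3-dioxolan-4-one | C/C(CCCC(C)(C)/C=C/C=C)=C1\C(=O)O[C@H](C(C)(C)C)O1
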